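Hold the balance: left-handed substrate, right-handed substrate and both products sum to the charge, so subtract to get the right-handed substrate that nobody read.

the same everywhere: gas 61 mM (held)

| flask | left-handed substrate | right-handed substrate | remark | time |
|---|---|---|---|---|
| spring | 0.15 M | 0.15 M | run made earlier |  |
| noon | 0.22 M | 0.22 M | run made earlier |  |
| flask | 0.30 M | 0.30 M |  | 2.0 h |

| run | time / min | left-handed product / % | right-handed product / % | left-handed substrate / % |
|---|---|---|---|---|
| spring | 10.0 | 4 | 3 | 44 |
| spring | 20.0 | 11 | 5 | 37 |
| spring | 30.0 | 17 | 15 | 28 |
| spring | 60.0 | 34 | 30 | 12 |
| spring | 120 | 43 | 47 | 0 |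
| noon | 10.0 | 5 | 4 | 45 |
| noon | 20.0 | 12 | 8 | 39 |
| noon | 30.0 | 13 | 16 | 32 |
| noon | 60.0 | 27 | 22 | 16 |
| noon | 120 | 39 | 47 | 4 |

(readings scatter by 2 percentage points)

* excess of left-handed product over right-handed product in the product at 12 min
* excess of left-handed product over right-handed product in the product at 2.0 h
* part of the left-handed substrate and right-handed substrate charged together that has reacted at 2.0 h

- coupling partner is single-handed; left-handed substrate and right-handed substrate are mirror images of each other, charged as a racemate, each of them at the stated concentration
- at the start none of the gas is in solution
- an excess is the difference of the two amounts in percent of their sum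
- an excess is below zero if the other one leads
- the handed part of coupling partner does not stay in what it makes, so the products of the two hands are mirror images too

How do the hands compare? Assume both are first order in the same c(coupling partner). It then cancels, gas lag included, from s, the selectivity factor: the log drop of the right-handed substrate over that of the left-handed substrate, each on its own charge. Take one late reading from each run: the spring run at 60.0 min gives 0.514, the noon run at 120 min gives 0.637, so read s as 0.576. Equal charges then start the product excess at (1 − s)/(1 + s), and I commit to 26.9% for 12 min.

How far does the flask get by 2.0 h? The noon log drop at 60.0 min is 0.798 of the spring one. Apply that factor once more to the noon drop at 120 min: I reckon the flask keeps 13.3% of its left-handed substrate and 31.3% of its right-handed substrate, so I commit to 77.7% reacted.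

Do products stay as formed? My substrate estimates for the flask count to a product excess of 11.6% at 2.0 h, but the noon run at 120 min reads 16 percentage points below its own count. Subtract that reading, scatter included, and I commit to −4.69% for the flask.

The forecast says 20%, −2% and 81%, holding that “left-hand product leaks away slowly”.

The flask gives 23.3%, 1.09% and 79.8%.

    coupling partner + left-handed substrate → left-handed product (k = 0.813 L mol⁻¹ min⁻¹)
    2 coupling partner → homo dimer (k = 0.294 L mol⁻¹ min⁻¹)
    left-handed product ⇌ right-handed product (k = 0.00932 min⁻¹)
    gas ⇌ coupling partner, rate k4*(csat - [coupling partner]) (kL = 0.118 min⁻¹)
    coupling partner + right-handed substrate → right-handed product (k = 0.469 L mol⁻¹ min⁻¹)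

The flask's product excess stood at 18.0% after 0.500 h and 10.8% after 1.00 h. Put s on the flask at 2.00 h: 12% of the left-handed substrate remaining gives 28.8% of the right-handed substrate, and the flask holds 29%. Put it on the spring run at 30.0 min: the left-handed substrate reading gives 35.8% of the two charged as right-handed substrate, and the balance of the readings gives 40.0%.

(The earlier runs and the new flask are calculated with made-up constants, noise included.)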